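**Retrosynthetic overview**

1. The strategy rests on ring A (C4a, C5, C6, C7, C8, C8a): it carries oxygen on C5, C7 and C8a (O1), the alternating pattern of a folded triketide, and its C5–C6 bond joins a former carboxyl carbon (C5) to a former methyl carbon (C6).
2. Key disconnection: C5–C6 by an intramolecular Claisen condensation, leading back to 4-pyranone 14. In 14 ring C is already closed (O1–C8a in place), the ester sits on C4a, and the arm on C8a carries C8, the acetyl group (C7, C6) and the stereocentre.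
3. 14 is cut at C8–C8a into the 2-methylsulfanyl-pyranone 6 and the regiodefined enolate 13. The stereocentre comes from a rhodium/BINAP-catalysed conjugate arylation of (E)-pent-3-en-2-one with trapping of the enolate.
4. 6 comes from the ketene dithioacetal of a benzyloxyacetoacetate by aroylation at C4 and ring closure.
5. Ring order: ring B is bought, ring C (the pyranone) is made first, ring A last; O7-methylation and hydrogenolysis finish the synthesis.

Key step: step 5

Remark: atoms of intermediates are numbered as in the final flavone (O1, C2–C4, C4a, C5–C8, C8a); (S)-BINAP is assumed to deliver aryl to the C3-si face of (E)-pent-3-en-2-one as it does with other (E)-acceptors, so (R)-BINAP is specified for the (S) centre.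

**Step 1**
Reactants: 1 methyl 4-(benzyloxy)-3-oxobutanoate
Product: 2 methyl 4-(benzyloxy)-2-[bis(methylsulfanyl)methylidene]-3-oxobutanoate
Conditions: K2CO3 (2.5 equiv), CS2, DMF, 0 °C; then MeI (2.2 equiv), 0 °C → rt
Reagents that add atoms: carbon disulfide S=C=S; iodomethane CI
Why: Double deprotonation of the C2 methylene (far more acidic than C4), addition to CS2 and twofold S-methylation is the standard α-oxo ketene dithioacetal synthesis of β-keto esters.

**Step 2**
Reactants: 2 methyl 4-(benzyloxy)-2-[bis(methylsulfanyl)methylidene]-3-oxobutanoate; 3 4-methoxybenzoyl chloride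
Product: 6 methyl 5-(benzyloxy)-6-(4-methoxyphenyl)-2-(methylsulfanyl)-4-oxo-4H-pyran-3-carboxylate, via lithium enolate 4 (not isolated), via diketone 5 (not isolated)
Conditions: LiN(SiMe3)2 (2.1 equiv), THF, −78 °C; 3, −78 → 0 °C; then CF3CO2H, CH2Cl2, rt
Reagents that add atoms: none
Why: Deprotonation at C4 (the only enolisable carbon left) and Claisen-type C-aroylation, with the second equivalent of base taking up the acidic diketone, should give 5, whose aroyl enol oxygen then adds to the protonated dithioacetal carbon and expels methanethiol (6-endo addition–elimination) to close the 2-methylsulfanyl-4-pyranone.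

**Step 3**
Reactants: 7 1-(benzyloxy)-4-bromobenzene; 8 (E)-pent-3-en-2-one
Product: 12 trimethyl({(2Z,4S)-4-[4-(benzyloxy)phenyl]pent-2-en-2-yl}oxy)silane, via aryllithium 9 (not isolated), via aryltitanium 10 (not isolated), via titanium enolate 11 (not isolated)
Conditions: n-BuLi, THF, −78 °C; ClTi(OiPr)3, −78 → 20 °C; 8, [Rh(OH)((R)-BINAP)]2 (3 mol% Rh), THF, 20 °C; then LiOiPr, Me3SiCl, 20 °C
Reagents that add atoms: chlorotrimethylsilane C[Si](C)(C)Cl
Why: Bromine–lithium exchange and transmetalation give the aryltitanium reagent for a Hayashi-type rhodium-catalysed asymmetric 1,4-addition, in which (R)-BINAP is expected to direct aryl transfer to the C3-re face of the s-cis enone and so set the (S) centre, and the regiodefined titanium enolate is silylated on oxygen after conversion to the titanate with LiOiPr.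

**Step 4**
Reactants: 12 trimethyl({(2Z,4S)-4-[4-(benzyloxy)phenyl]pent-2-en-2-yl}oxy)silane; 6 methyl 5-(benzyloxy)-6-(4-methoxyphenyl)-2-(methylsulfanyl)-4-oxo-4H-pyran-3-carboxylate
Product: 14 methyl 5-(benzyloxy)-2-{(3RS,4S)-4-[4-(benzyloxy)phenyl]-2-oxopentan-3-yl}-6-(4-methoxyphenyl)-4-oxo-4H-pyran-3-carboxylate, via lithium enolate 13 (not isolated)
Conditions: 12 (2.1 equiv), MeLi (2.1 equiv), THF, 0 °C; then 6 (1 equiv), −78 → −20 °C; aq. NH4Cl
Reagents that add atoms: none
Why: Methyllithium cleaves the Si–O bond to release the lithium enolate with its double bond fixed at C2–C3, which should add through C3 to the pyranone carbon bearing SMe (β to both the ring ketone and the ester) and expel thiomethoxide (conjugate addition–elimination at a vinylogous thioester), the second equivalent of enolate taking up the acidic product proton so that no amide base is present to form the methyl-side enolate, and the benzylic centre is untouched.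

**Step 5**
Reactants: 14 methyl 5-(benzyloxy)-2-{(3RS,4S)-4-[4-(benzyloxy)phenyl]-2-oxopentan-3-yl}-6-(4-methoxyphenyl)-4-oxo-4H-pyran-3-carboxylate
Product: 16 3-(benzyloxy)-8-{(1R)-1-[4-(benzyloxy)phenyl]ethyl}-5,7-dihydroxy-2-(4-methoxyphenyl)-4H-chromen-4-one, via dianion 15 (not isolated)
Conditions: LiN(iPr)2 (3.2 equiv), THF, −78 → 0 °C; aq. NH4Cl
Reagents that add atoms: none
Why: Proposed new method: LiN(iPr)2 should first remove the C8 proton of 14 (vinylogous to the ring carbonyl and α to the ketone) and then a proton of the C6 methyl group, giving dianion 15, whose terminal carbanion adds to the neighbouring ester carbonyl, methoxide leaves, and the cyclohexenedione so formed enolises twice to the aromatic 5,7-diol. The closest known reactions are the terminal C-acylation of 1,3-dicarbonyl dianions by esters, the Dieckmann-type closure of 2-(2-oxopropyl)benzoates to naphthalene-1,3-diols and the Claisen folding of open poly-β-carbonyl chains to phloroglucinols, the chain here being held in its cyclodehydrated 4-pyranone form. Ring A closes by a 6-(enolendo)-exo-trig attack of C6 on the ester carbon (C5), with C5, C4a, C8a, C8 and C7 already lying in one conjugated plane. No stereocentre is formed, and the benzylic centre has no acidic hydrogen and keeps its spatial arrangement, its descriptor changing from S to R only because C8 becomes an aromatic carbon of higher priority. The step needs C-acylation at C6 instead of O-acylation by the enolate oxygen on C7 (which would give a fused 2-pyranone); this is secured by forming the dianion, whose most basic and most nucleophilic site is the terminal carbon, and by the low temperature, while the bulky arylethyl group should prefer the side of C8 facing O1 and so turn the enolate arm towards the ester. Substitution at C8 and not C6 is fixed in advance because O1 is already bonded to C8a.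

**Step 6**
Reactants: 16 3-(benzyloxy)-8-{(1R)-1-[4-(benzyloxy)phenyl]ethyl}-5,7-dihydroxy-2-(4-methoxyphenyl)-4H-chromen-4-one
Product: 17 3-(benzyloxy)-8-{(1R)-1-[4-(benzyloxy)phenyl]ethyl}-5-hydroxy-7-methoxy-2-(4-methoxyphenyl)-4H-chromen-4-one
Conditions: MeI (1.2 equiv), K2CO3, acetone, rt
Reagents that add atoms: iodomethane CI
Why: The 7-hydroxyl is the more acidic and the only free phenol, the 5-hydroxyl being tied up in a hydrogen bond to the C4 carbonyl, so a Williamson methylation with a slight excess of MeI should be selective for O7.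

**Step 7**
Reactants: 17 3-(benzyloxy)-8-{(1R)-1-[4-(benzyloxy)phenyl]ethyl}-5-hydroxy-7-methoxy-2-(4-methoxyphenyl)-4H-chromen-4-one
Product: 18 3,5-dihydroxy-8-[(1R)-1-(4-hydroxyphenyl)ethyl]-7-methoxy-2-(4-methoxyphenyl)-4H-chromen-4-one (CNP0223021.1)
Conditions: H2 (1 atm), Pd/C (10 wt%), EtOAc/MeOH, rt
Reagents that add atoms: none
Why: Catalytic hydrogenolysis should cleave both O-benzyl groups, while the tetrasubstituted C2–C3 double bond of the flavonol, the methyl ethers and the diarylmethine C–C bonds are inert at one atmosphere of hydrogen.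

**Compound list**

1 | methyl 4-(benzyloxy)-3-oxobutanoate | COC(=O)CC(=O)COCc1ccccc1 | starting material
2 | methyl 4-(benzyloxy)-2-[bis(methylsulfanyl)methylidene]-3-oxobutanoate | COC(=O)C(=C(SC)SC)C(=O)COCc1ccccc1 | intermediate
3 | 4-methoxybenzoyl chloride | COc1ccc(C(=O)Cl)cc1 | starting material
4 | lithium C4-enolate of 2 (geometry not defined) | COC(=O)C(=C(SC)SC)C(O[Li])=COCc1ccccc1 | intermediate
5 | methyl 4-(benzyloxy)-2-[bis(methylsulfanyl)methylidene]-5-(4-methoxyphenyl)-3,5-dioxopentanoate | COC(=O)C(=C(SC)SC)C(=O)C(OCc1ccccc1)C(=O)c1ccc(OC)cc1 | intermediate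
6 | methyl 5-(benzyloxy)-6-(4-methoxyphenyl)-2-(methylsulfanyl)-4-oxo-4H-pyran-3-carboxylate | COC(=O)c1c(SC)oc(-c2ccc(OC)cc2)c(OCc2ccccc2)c1=O | intermediate
7 | 1-(benzyloxy)-4-bromobenzene | Brc1ccc(OCc2ccccc2)cc1 | starting material
8 | (E)-pent-3-en-2-one | C/C=C/C(C)=O | starting material
9 | [4-(benzyloxy)phenyl]lithium | [Li]c1ccc(OCc2ccccc2)cc1 | intermediate
10 | [4-(benzyloxy)phenyl]tri(propan-2-yloxy)titanium | CC(C)O[Ti](OC(C)C)(OC(C)C)c1ccc(OCc2ccccc2)cc1 | intermediate
11 | ({(2Z,4S)-4-[4-(benzyloxy)phenyl]pent-2-en-2-yl}oxy)tri(propan-2-yloxy)titanium | C/C(O[Ti](OC(C)C)(OC(C)C)OC(C)C)=C/[C@H](C)c1ccc(OCc2ccccc2)cc1 | intermediate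
12 | trimethyl({(2Z,4S)-4-[4-(benzyloxy)phenyl]pent-2-en-2-yl}oxy)silane | C/C(O[Si](C)(C)C)=C/[C@H](C)c1ccc(OCc2ccccc2)cc1 | intermediate
13 | lithium (2Z,4S)-4-[4-(benzyloxy)phenyl]pent-2-en-2-olate | C/C(O[Li])=C/[C@H](C)c1ccc(OCc2ccccc2)cc1 | intermediate
14 | methyl 5-(benzyloxy)-2-{(3RS,4S)-4-[4-(benzyloxy)phenyl]-2-oxopentan-3-yl}-6-(4-methoxyphenyl)-4-oxo-4H-pyran-3-carboxylate | COc1ccc(-c2oc(C(C(C)=O)[C@H](C)c3ccc(OCc4ccccc4)cc3)c(C(=O)OC)c(=O)c2OCc2ccccc2)cc1 | intermediate
15 | dilithium C8,C6-dianion of 14 (benzylic centre unchanged) | [Li+].[Li+].[CH2-]C(=O)[C-]([C@H](C)c1ccc(OCc2ccccc2)cc1)c1oc(-c2ccc(OC)cc2)c(OCc2ccccc2)c(=O)c1C(=O)OC | intermediate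
16 | 3-(benzyloxy)-8-{(1R)-1-[4-(benzyloxy)phenyl]ethyl}-5,7-dihydroxy-2-(4-methoxyphenyl)-4H-chromen-4-one | COc1ccc(-c2oc3c([C@H](C)c4ccc(OCc5ccccc5)cc4)c(O)cc(O)c3c(=O)c2OCc2ccccc2)cc1 | intermediate
17 | 3-(benzyloxy)-8-{(1R)-1-[4-(benzyloxy)phenyl]ethyl}-5-hydroxy-7-methoxy-2-(4-methoxyphenyl)-4H-chromen-4-one | COc1ccc(-c2oc3c([C@H](C)c4ccc(OCc5ccccc5)cc4)c(OC)cc(O)c3c(=O)c2OCc2ccccc2)cc1 | intermediate
18 | 3,5-dihydroxy-8-[(1R)-1-(4-hydroxyphenyl)ethyl]-7-methoxy-2-(4-methoxyphenyl)-4H-chromen-4-one | COc1ccc(-c2oc3c([C@H](C)c4ccc(O)cc4)c(OC)cc(O)c3c(=O)c2O)cc1 | target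

**Step count and risks**

Total steps: 7. Longest linear sequence: 6 steps (1 → 2 → 6 → 14 → 16 → 17 → 18; the branch 7 + 8 → 12 joins at step 4).

Steps most likely to fail:

1. Step 5 (proposed new method). The second deprotonation may stay incomplete, so that the monoanion closes through the C7 enolate oxygen onto the ester (enol-lactonisation), or the base may attack the pyranone ring instead.
   Fallback by known chemistry, which attaches the side chain to a preformed ring A. It sets out from 7 and 3 and comes back to the route at 18.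
   - Suzuki–Miyaura vinylation of 7 (CH2=CHBF3K, PdCl2(dppf), Cs2CO3, THF/H2O) would give 1-(benzyloxy)-4-ethenylbenzene F1.
   - Copper-catalysed asymmetric Markovnikov hydroboration (CuCl, NaOtBu, the DTBM-SEGPHOS enantiomer that leads to the R product, pinacolborane) would give 2-{(1R)-1-[4-(benzyloxy)phenyl]ethyl}-4,4,5,5-tetramethyl-1,3,2-dioxaborolane F2.
   - In parallel, 3 would aroylate (pyridine) the phenol of 2-(benzyloxy)-1-(2-hydroxy-4,6-dimethoxyphenyl)ethan-1-one F3, itself made by Hoesch acylation of 3,5-dimethoxyphenol with benzyloxyacetonitrile (ZnCl2, HCl), to give 2-[(benzyloxy)acetyl]-3,5-dimethoxyphenyl 4-methoxybenzoate F4.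
   - Baker–Venkataraman rearrangement (KOH, pyridine) would give 2-(benzyloxy)-1-(2-hydroxy-4,6-dimethoxyphenyl)-3-(4-methoxyphenyl)propane-1,3-dione F5, and acid cyclodehydration (H2SO4, AcOH) would give 3-(benzyloxy)-5,7-dimethoxy-2-(4-methoxyphenyl)-4H-chromen-4-one F6.
   - Iodination (I2, AgO2CCF3, CH2Cl2), which goes to C8 in 5,7-dimethoxyflavones, would give 3-(benzyloxy)-8-iodo-5,7-dimethoxy-2-(4-methoxyphenyl)-4H-chromen-4-one F7.
   - Stereoretentive Suzuki–Miyaura coupling of the secondary benzylic boronate F2 with F7 (Pd2(dba)3, PPh3, Ag2O, DME, 85 °C) would give 3-(benzyloxy)-8-{(1R)-1-[4-(benzyloxy)phenyl]ethyl}-5,7-dimethoxy-2-(4-methoxyphenyl)-4H-chromen-4-one F8.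
   - BCl3 (CH2Cl2, −78 → 0 °C) would remove both benzyl groups and the chelated 5-O-methyl group to give 18.

2. Step 4. Attack of the hindered secondary enolate carbon at the SMe-bearing carbon may be slow, so that proton transfer to the enolate, drift of the enolate to its methyl-side regioisomer, or addition to the ester carbonyl takes over.
   Fallback with a cationic electrophile and a neutral nucleophile. It sets out from 6 and 12 and comes back at 14.
   - Me3SiOSO2CF3 (CH2Cl2, 2,6-lutidine, −78 °C) would turn 6 into 5-(benzyloxy)-3-(methoxycarbonyl)-6-(4-methoxyphenyl)-2-(methylsulfanyl)-4-[(trimethylsilyl)oxy]pyrylium trifluoromethanesulfonate F9.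
   - Silyl enol ether 12 (1.2 equiv) would add to F9 at the SMe-bearing carbon in a Mukaiyama-type addition; loss of the methylsulfanyl group as its silyl sulfide and aqueous work-up would restore the pyranone as 14.
   - No basic enolate and no excess of the chiral fragment are involved.

3. Step 2. The enolate may be aroylated on oxygen instead of carbon, or the ring may close through the ester with loss of methanol instead of through the dithioacetal carbon.
   Fallback by aldol addition and oxidation. It sets out from 2 and comes back at 5.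
   - The enolate 4 of 2 (LiN(SiMe3)2, THF, −78 °C) would add to 4-methoxybenzaldehyde to give methyl 4-(benzyloxy)-2-[bis(methylsulfanyl)methylidene]-5-hydroxy-5-(4-methoxyphenyl)-3-oxopentanoate F10 as a diastereomer mixture.
   - Dess–Martin oxidation (CH2Cl2, rt) would give 5, which is cyclised with CF3CO2H as in step 2.

**Further compounds**

F1 | step 5 | 1-(benzyloxy)-4-ethenylbenzene | C=Cc1ccc(OCc2ccccc2)cc1
F2 | step 5 | 2-{(1R)-1-[4-(benzyloxy)phenyl]ethyl}-4,4,5,5-tetramethyl-1,3,2-dioxaborolane | C[C@@H](B1OC(C)(C)C(C)(C)O1)c1ccc(OCc2ccccc2)cc1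
F3 | step 5 | 2-(benzyloxy)-1-(2-hydroxy-4,6-dimethoxyphenyl)ethan-1-one | COc1cc(O)c(C(=O)COCc2ccccc2)c(OC)c1
F4 | step 5 | 2-[(benzyloxy)acetyl]-3,5-dimethoxyphenyl 4-methoxybenzoate | COc1ccc(C(=O)Oc2cc(OC)cc(OC)c2C(=O)COCc2ccccc2)cc1
F5 | step 5 | 2-(benzyloxy)-1-(2-hydroxy-4,6-dimethoxyphenyl)-3-(4-methoxyphenyl)propane-1,3-dione | COc1ccc(C(=O)C(OCc2ccccc2)C(=O)c2c(O)cc(OC)cc2OC)cc1
F6 | step 5 | 3-(benzyloxy)-5,7-dimethoxy-2-(4-methoxyphenyl)-4H-chromen-4-one | COc1ccc(-c2oc3cc(OC)cc(OC)c3c(=O)c2OCc2ccccc2)cc1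
F7 | step 5 | 3-(benzyloxy)-8-iodo-5,7-dimethoxy-2-(4-methoxyphenyl)-4H-chromen-4-one | COc1ccc(-c2oc3c(I)c(OC)cc(OC)c3c(=O)c2OCc2ccccc2)cc1
F8 | step 5 | 3-(benzyloxy)-8-{(1R)-1-[4-(benzyloxy)phenyl]ethyl}-5,7-dimethoxy-2-(4-methoxyphenyl)-4H-chromen-4-one | COc1ccc(-c2oc3c([C@H](C)c4ccc(OCc5ccccc5)cc4)c(OC)cc(OC)c3c(=O)c2OCc2ccccc2)cc1
F9 | step 4 | 5-(benzyloxy)-3-(methoxycarbonyl)-6-(4-methoxyphenyl)-2-(methylsulfanyl)-4-[(trimethylsilyl)oxy]pyrylium trifluoromethanesulfonate | COC(=O)c1c(SC)[o+]c(-c2ccc(OC)cc2)c(OCc2ccccc2)c1O[Si](C)(C)C.[O-]S(=O)(=O)C(F)(F)F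
F10 | step 2 | methyl 4-(benzyloxy)-2-[bis(methylsulfanyl)methylidene]-5-hydroxy-5-(4-methoxyphenyl)-3-oxopentanoate | COC(=O)C(=C(SC)SC)C(=O)C(OCc1ccccc1)C(O)c1ccc(OC)cc1
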